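**Plan**
- Numbering of the central phenol ring: C1 (OH), C2 (4-hydroxybenzyl), C3 (CH2CH2 bridge to the 3-hydroxy-5-methoxyphenyl ring A), C4 (4-hydroxybenzyl), C5-H, C6-H.
- Cuts: the bridge is raised to an E-stilbene and the four phenols become benzyl ethers. C3–C(vinyl) and C4–CH2(aryl) are then cut together, giving a C3 iodide, a benzylic chloride and the ring-A styrene. The CH2–aryl bond of the C2 benzyl group and the C1–O bond lead back to 2-fluoro-6-iodobenzaldehyde, and the vinyl–ring A bond leads back to a bromophenol.
- Enabling feature: C3 and C4 are adjacent ring carbons that both carry carbon groups, and the other neighbour of C3 (C2) is already alkylated. A C3 iodide with a free C4–H is therefore the ipso/ortho pair of a palladium/norbornene relay, with the required ortho blocking group in place.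
- Forward order: no ring is formed at any stage, since all four benzene rings are bought. C1–O is made first, then the C2 benzyl group, with ring A vinylated in parallel. C4–CH2 and C3–vinyl follow in one pot, and one hydrogenation finishes the route.
- Stereochemistry: the target has none. The racemic carbinol and the E-alkene formed on the way are both erased.

Key step: step 6

Remark: the target has no stereocentre, stereogenic axis or double-bond isomerism, so it is one achiral compound and no enantiocontrol is needed.

**Step 1**
Reactants: 1 2-fluoro-6-iodobenzaldehyde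
Product: 2 2-(benzyloxy)-6-iodobenzaldehyde
Conditions: BnOH, NaH, DMF, 0 °C → rt
Reagents that add atoms: benzyl alcohol, OCc1ccccc1
Why: Nucleophilic aromatic substitution (addition–elimination), in which the ortho-formyl group stabilises the Meisenheimer adduct and fluoride leaves far more readily than iodide, so only C–F is exchanged and the C–I bond is kept.

**Step 2**
Reactants: 2 2-(benzyloxy)-6-iodobenzaldehyde; 3 1-(benzyloxy)-4-bromobenzene
Product: 5 (±)-[2-(benzyloxy)-6-iodophenyl][4-(benzyloxy)phenyl]methanol, via 4-(benzyloxy)phenylmagnesium bromide 4 (not isolated)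
Conditions: 3, Mg, THF, reflux; then added to 2, THF, −78 → 0 °C; aq NH4Cl
Reagents that add atoms: magnesium, [Mg] (held in 4 only, lost on work-up)
Why: Grignard 1,2-addition, in which carbonyl attack by an aryl Grignard at low temperature is much faster than aryl–aryl iodine–magnesium exchange (as in routine 2-iodobenzhydrol preparations), and the new carbinol centre forms racemic and is deleted in step 3.

**Step 3**
Reactants: 5 (±)-[2-(benzyloxy)-6-iodophenyl][4-(benzyloxy)phenyl]methanol
Product: 6 1-(benzyloxy)-2-[4-(benzyloxy)benzyl]-3-iodobenzene
Conditions: Et3SiH (3 equiv), TFA (added last), CH2Cl2, 0 °C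
Reagents that add atoms: none
Why: Ionic hydrogenation (Kursanov–Parnes), in which TFA ionises the doubly benzylic alcohol to a cation stabilised by the para- and ortho-benzyloxy groups and excess silane traps it with hydride, while the aryl iodide and aryl benzyl ethers are inert at 0 °C.

**Step 4**
Reactants: 7 3-bromo-5-methoxyphenol
Product: 8 1-(benzyloxy)-3-bromo-5-methoxybenzene
Conditions: BnBr, K2CO3, DMF, rt
Reagents that add atoms: benzyl bromide, BrCc1ccccc1
Why: Williamson ether synthesis on the only acidic OH, with the aryl bromide and methyl ether as spectators.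

**Step 5**
Reactants: 8 1-(benzyloxy)-3-bromo-5-methoxybenzene
Product: 9 1-(benzyloxy)-3-methoxy-5-vinylbenzene
Conditions: vinyl-Bpin, Pd(dppf)Cl2 (cat.), K2CO3, dioxane/H2O, 85 °C (BHT trace)
Reagents that add atoms: vinylboronic acid pinacol ester, C=CB1OC(C)(C)C(C)(C)O1
Why: Suzuki–Miyaura vinylation of an unhindered aryl bromide, a standard way to styrenes that leaves both aryl ethers untouched.

**Step 6**
Reactants: 6 1-(benzyloxy)-2-[4-(benzyloxy)benzyl]-3-iodobenzene; 9 1-(benzyloxy)-3-methoxy-5-vinylbenzene; 10 4-(benzyloxy)benzyl chloride
Product: 11 (E)-1-(benzyloxy)-2,4-bis[4-(benzyloxy)benzyl]-3-[3-(benzyloxy)-5-methoxystyryl]benzene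
Conditions: Pd(OAc)2 (10 mol %), P(2-furyl)3 (20 mol %), norbornene (2 equiv), Cs2CO3 (3 equiv, dried), 10 (2 equiv, in portions), 9 (3 equiv), anhydrous degassed MeCN, 85 °C, sealed tube
Reagents that add atoms: none
Why: Pd(0) inserts into the C3–I bond of 6, norbornene undergoes syn-exo carbopalladation, and because the norbornyl-palladium has no accessible syn β-hydrogen, carbonate-assisted palladation of the neighbouring C4–H closes a five-membered aryl-norbornyl palladacycle. This electron-rich Pd(II) centre takes up benzylic chloride 10 by oxidative addition to Pd(IV), reductive elimination forms C4–CH2Ar, and with C2 and C4 both filled, steric strain expels norbornene by β-carbon elimination and returns palladium to C3. The C3–palladium species then inserts styrene 9 at its terminal carbon, syn β-hydride elimination releases the stilbene, and the carbonate regenerates Pd(0). The closest known reaction type is the Catellani ortho-alkylation/ipso-Heck sequence of ortho-substituted aryl iodides, for which benzylic chlorides are established alkylating partners and styrenes established terminators. No ring of the product closes and no stereocentre is created; only the E geometry is set, by syn insertion and syn elimination through the less crowded rotamer, and step 7 erases it. Site selectivity is secured by the C2 benzyl group, which leaves C4–H as the only ortho C–H and supplies the ortho effect; the order of events is secured because the aryl iodide beats the benzylic chloride for Pd(0) and strained norbornene beats the styrene for the first arylpalladium; clean termination relies on excess 9, moderate temperature and dry base to hold back fluorene-forming C–H palladation of the flanking benzyl rings and ipso-reduction.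

**Step 7**
Reactants: 11 (E)-1-(benzyloxy)-2,4-bis[4-(benzyloxy)benzyl]-3-[3-(benzyloxy)-5-methoxystyryl]benzene
Product: 12 2,4-bis(4-hydroxybenzyl)-3-[2-(3-hydroxy-5-methoxyphenyl)ethyl]phenol (CNP0518900.0)
Conditions: H2 (1–4 bar), 10 % Pd/C, THF/MeOH, rt
Reagents that add atoms: none
Why: Heterogeneous catalytic hydrogenation, which saturates the stilbene double bond and hydrogenolyses the four aryl benzyl ethers in one operation, while the aryl methyl ether and the diarylmethane C–C bonds are inert.

**Compound list**
1 | 2-fluoro-6-iodobenzaldehyde | O=Cc1c(F)cccc1I | starting material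
2 | 2-(benzyloxy)-6-iodobenzaldehyde | O=Cc1c(OCc2ccccc2)cccc1I | intermediate
3 | 1-(benzyloxy)-4-bromobenzene | Brc1ccc(OCc2ccccc2)cc1 | starting material
4 | 4-(benzyloxy)phenylmagnesium bromide (not isolated) | Br[Mg]c1ccc(OCc2ccccc2)cc1 | intermediate
5 | (±)-[2-(benzyloxy)-6-iodophenyl][4-(benzyloxy)phenyl]methanol (racemic) | OC(c1ccc(OCc2ccccc2)cc1)c1c(OCc2ccccc2)cccc1I | intermediate
6 | 1-(benzyloxy)-2-[4-(benzyloxy)benzyl]-3-iodobenzene | Ic1cccc(OCc2ccccc2)c1Cc1ccc(OCc2ccccc2)cc1 | intermediate
7 | 3-bromo-5-methoxyphenol | COc1cc(O)cc(Br)c1 | starting material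
8 | 1-(benzyloxy)-3-bromo-5-methoxybenzene | COc1cc(OCc2ccccc2)cc(Br)c1 | intermediate
9 | 1-(benzyloxy)-3-methoxy-5-vinylbenzene | C=Cc1cc(OC)cc(OCc2ccccc2)c1 | intermediate
10 | 4-(benzyloxy)benzyl chloride | ClCc1ccc(OCc2ccccc2)cc1 | starting material
11 | (E)-1-(benzyloxy)-2,4-bis[4-(benzyloxy)benzyl]-3-[3-(benzyloxy)-5-methoxystyryl]benzene | COc1cc(OCc2ccccc2)cc(/C=C/c2c(Cc3ccc(OCc4ccccc4)cc3)ccc(OCc3ccccc3)c2Cc2ccc(OCc3ccccc3)cc2)c1 | intermediate
12 | 2,4-bis(4-hydroxybenzyl)-3-[2-(3-hydroxy-5-methoxyphenyl)ethyl]phenol | COc1cc(O)cc(CCc2c(Cc3ccc(O)cc3)ccc(O)c2Cc2ccc(O)cc2)c1 | target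

**Total step count:** 7. **Longest linear sequence:** 5 (steps 1, 2, 3, 6, 7).

**Steps most likely to fail**

Step 6. After norbornene has left, insertion of the styrene at the doubly flanked C3–palladium centre may be too slow. It could lose to C–H palladation of a neighbouring benzyl ring (fluorene closure), or to hydride delivery from benzylic alkoxide formed by carbonate attack on 10 (ipso-reduction). Compound 10 may also be drained by its own oxidative addition to Pd(0). The fallback changes the termination from olefin insertion to alkynyl transfer, which needs no insertion at the crowded carbon.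
- It sets out from 8. Sonogashira coupling with trimethylsilylacetylene (PdCl2(PPh3)2, CuI, Et3N, 70 °C) should give {[3-(benzyloxy)-5-methoxyphenyl]ethynyl}trimethylsilane F1.
- K2CO3 in MeOH should then give 1-(benzyloxy)-3-ethynyl-5-methoxybenzene F2.
- Iodide 6, chloride 10 and slowly added F2 are combined under palladium/norbornene catalysis in the known ortho-alkylation/ipso-alkynylation mode. This should give 1-(benzyloxy)-2,4-bis[4-(benzyloxy)benzyl]-3-{[3-(benzyloxy)-5-methoxyphenyl]ethynyl}benzene F3.
- Hydrogenation under the conditions of step 7 should take F3 directly to 12, where the route is rejoined.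

Step 1. Benzyloxide may transfer hydride to the aldehyde (Meerwein–Ponndorf or Cannizzaro-type redox), or it may rest as the hemiacetal alkoxide, which slows the substitution. The fallback installs the oxygen with a poorer hydride donor and exchanges the alkyl group afterwards.
- It sets out from 1. NaOMe in MeOH at reflux should give 2-iodo-6-methoxybenzaldehyde F4.
- BCl3 in CH2Cl2, guided by chelation to the formyl oxygen, should cleave the methyl ether to 2-hydroxy-6-iodobenzaldehyde F5.
- Williamson benzylation (BnBr, K2CO3, DMF) comes back to the route at 2.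

Step 7. The fourfold hydrogenolysis may stall at partly benzylated stages as solubility changes, or the catalyst may be poisoned by traces of iodide or phosphine carried over from step 6. The fallback separates the two tasks and avoids a heterogeneous catalyst.
- It sets out from 11. Diimide reduction (TsNHNH2, NaOAc, DME/H2O, reflux) should saturate the alkene only, giving 1-(benzyloxy)-2,4-bis[4-(benzyloxy)benzyl]-3-{2-[3-(benzyloxy)-5-methoxyphenyl]ethyl}benzene F6.
- BCl3 with pentamethylbenzene as cation scavenger (CH2Cl2, −78 °C) should remove the four benzyl groups, spare the aryl methyl ether and arrive at 12.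

**Further compounds**
F1 | step 6 | {[3-(benzyloxy)-5-methoxyphenyl]ethynyl}trimethylsilane | COc1cc(OCc2ccccc2)cc(C#C[Si](C)(C)C)c1
F2 | step 6 | 1-(benzyloxy)-3-ethynyl-5-methoxybenzene | C#Cc1cc(OC)cc(OCc2ccccc2)c1
F3 | step 6 | 1-(benzyloxy)-2,4-bis[4-(benzyloxy)benzyl]-3-{[3-(benzyloxy)-5-methoxyphenyl]ethynyl}benzene | COc1cc(OCc2ccccc2)cc(C#Cc2c(Cc3ccc(OCc4ccccc4)cc3)ccc(OCc3ccccc3)c2Cc2ccc(OCc3ccccc3)cc2)c1
F4 | step 1 | 2-iodo-6-methoxybenzaldehyde | COc1cccc(I)c1C=O
F5 | step 1 | 2-hydroxy-6-iodobenzaldehyde | Oc1cccc(I)c1C=O
F6 | step 7 | 1-(benzyloxy)-2,4-bis[4-(benzyloxy)benzyl]-3-{2-[3-(benzyloxy)-5-methoxyphenyl]ethyl}benzene | COc1cc(OCc2ccccc2)cc(CCc2c(Cc3ccc(OCc4ccccc4)cc3)ccc(OCc3ccccc3)c2Cc2ccc(OCc3ccccc3)cc2)c1
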